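**Retrosynthetic overview**

1. The C5 propenoic acid goes back to an aryl aldehyde (Knoevenagel–Doebner condensation with malonic acid), and the 4-hydroxycinnamate ester to a primary alcohol plus 4-hydroxycinnamic acid (Mitsunobu esterification).
2. Ring B (the dihydrofuran O1–C2–C3–C3a–C7a) is cut at O1–C7a and C3–C3a; both bonds are formed in one palladium/norbornene (Catellani-type) annulation of an enantiopure terminal epoxide with a para-substituted iodoarene.
3. Enabling feature: O1–C2–C3 of ring B is a masked monosubstituted oxirane (O1 stays on the stereogenic C2, the unsubstituted C3 methylene is the electrophilic carbon), and in ring A the oxygen-bearing C7a is para to the substituted C5, so the two C–H bonds ortho to iodine in the precursor are equivalent and C3a/C7a follow without a regiochemical choice.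
4. Both stereocentres (C2 and the side-chain carbon) are carried by the epoxide and come from one Evans syn-aldol reaction of a propanoyl oxazolidinone with chloroacetaldehyde.
5. Ring order: ring A (benzene) is bought intact as 4-iodobenzaldehyde, ring B is closed in the key step; no other ring is built.

Key step: step 6

Remark (assumption): anhydrous chloroacetaldehyde is taken to be obtained by drying and distilling the commercial aqueous solution just before use, and the bridgehead-substituted norbornene of step 6 (1-methylbicyclo[2.2.1]hept-2-ene, not incorporated into any product) is taken to be at hand as a reagent.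

**Route**

Step 1
Reactants: 1 (4R)-4-benzyl-3-propanoyl-1,3-oxazolidin-2-one; 2 chloroacetaldehyde (anhydrous)
Product: 5 (4R)-4-benzyl-3-[(2R,3R)-4-chloro-3-hydroxy-2-methylbutanoyl]-1,3-oxazolidin-2-one, via dibutylboron Z-enolate 3 (not isolated), via dibutylboron aldolate 4 (not isolated)
Conditions: Bu2BOTf, iPr2NEt, CH2Cl2, −78 → 0 °C; then 2 (freshly distilled), −78 → 0 °C; then pH 7 buffer, MeOH, 30% aq H2O2, 0 °C
Reagents that add atoms: none
Why: Evans syn-aldol reaction: the Z-boron enolate 3 adds to the aldehyde through a closed chair (Zimmerman–Traxler) transition state in which the benzyl group of the auxiliary blocks one enolate face, which should set the (2R,3R) syn pair that becomes both stereocentres of the target.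

Step 2
Reactants: 5 (4R)-4-benzyl-3-[(2R,3R)-4-chloro-3-hydroxy-2-methylbutanoyl]-1,3-oxazolidin-2-one
Product: 6 (2S,3R)-4-chloro-2-methylbutane-1,3-diol
Conditions: LiBH4, THF, H2O (1 equiv), 0 °C
Reagents that add atoms: none
Why: Reductive cleavage of the auxiliary: borohydride attacks the more electrophilic exocyclic imide carbonyl and reduces it to the primary alcohol without touching either stereocentre, and the low temperature should keep the chlorohydrin alkoxide from closing prematurely.

Step 3
Reactants: 6 (2S,3R)-4-chloro-2-methylbutane-1,3-diol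
Product: 7 (2R,3S)-4-{[tert-butyl(dimethyl)silyl]oxy}-1-chloro-3-methylbutan-2-ol
Conditions: TBSCl (1.05 equiv), imidazole, CH2Cl2, 0 °C
Reagents that add atoms: tert-butyldimethylsilyl chloride, CC(C)(C)[Si](C)(C)Cl
Why: Kinetically selective silylation: the unhindered primary hydroxyl should react much faster than the secondary one flanked by two substituents.

Step 4
Reactants: 7 (2R,3S)-4-{[tert-butyl(dimethyl)silyl]oxy}-1-chloro-3-methylbutan-2-ol
Product: 8 tert-butyl(dimethyl){(2S)-2-[(2R)-oxiran-2-yl]propoxy}silane
Conditions: K2CO3, MeOH, 0 °C → rt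
Reagents that add atoms: none
Why: Intramolecular Williamson etherification (3-exo-tet): the secondary alkoxide displaces the primary chloride, so the C–O bond at the stereocentre is not broken and its configuration is retained.

Step 5
Reactants: 9 4-iodobenzaldehyde
Product: 10 2-(4-iodophenyl)-1,3-dioxolane
Conditions: HOCH2CH2OH, p-TsOH·H2O (cat.), toluene, reflux (Dean–Stark)
Reagents that add atoms: ethylene glycol, OCCO
Why: Acid-catalysed acetalisation with azeotropic removal of water masks the aldehyde, which would otherwise be exposed to alkoxide and organopalladium intermediates in step 6.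

Step 6
Reactants: 8 tert-butyl(dimethyl){(2S)-2-[(2R)-oxiran-2-yl]propoxy}silane; 10 2-(4-iodophenyl)-1,3-dioxolane
Product: 11 tert-butyl{(2S)-2-[(2S)-5-(1,3-dioxolan-2-yl)-2,3-dihydro-1-benzofuran-2-yl]propoxy}dimethylsilane
Conditions: Pd(OAc)2 (10 mol %), XPhos (20 mol %), 1-methylbicyclo[2.2.1]hept-2-ene (1 equiv), K2CO3 (2.5 equiv), NMP, 80 °C, argon; 10 in 1.5-fold excess
Reagents that add atoms: none
Why: Proposed new method: zerovalent palladium inserts into the C–I bond of 10, the arylpalladium adds across the norbornene and palladates an ortho C–H bond to give an aryl–norbornyl palladacycle of divalent palladium, which opens epoxide 8 by SN2 attack at the unsubstituted CH2 (to tetravalent palladium) and forms the C3–C3a bond by reductive elimination. β-Carbon elimination then expels the norbornene, and the aryl(alkoxo)palladium so formed, a six-membered oxapalladacycle, closes ring B by C(sp2)–O reductive elimination (O1–C7a), a formal [3+2] annulation. The closest known reaction type is the palladium/norbornene (Catellani-type) annulation of ortho-substituted aryl iodides with terminal epoxides to 2-substituted 2,3-dihydrobenzofurans, which transfers the configuration of enantiopure epoxides unchanged; new here is an aryl iodide with two free ortho positions, for which a second ortho alkylation must be suppressed. That is the task of the bridgehead-substituted norbornene, a mediator known to stop Catellani ortho amination, acylation and arylation of ortho-unsubstituted aryl iodides at the mono stage because its bridgehead group speeds up norbornene extrusion. No stereocentre is created: C2 is the epoxide CH, whose C–O bond is never broken, so (2R) in 8 becomes (2S) in 11 only through the change of substituent priorities, and the side-chain centre is a spectator. The arene regiochemistry is secured by the substrate, since iodine is para to the acetal carbon and both ortho C–H bonds are equivalent, and the epoxide regiochemistry by the steric bias of the monosubstituted oxirane for attack at CH2.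

Step 7
Reactants: 11 tert-butyl{(2S)-2-[(2S)-5-(1,3-dioxolan-2-yl)-2,3-dihydro-1-benzofuran-2-yl]propoxy}dimethylsilane
Product: 12 (2S)-2-[(2S)-1-hydroxypropan-2-yl]-2,3-dihydro-1-benzofuran-5-carbaldehyde
Conditions: 2 M aq HCl, THF, rt
Reagents that add atoms: water, O
Why: Aqueous acid should hydrolyse the dioxolane and the primary silyl ether in one operation, while the aryl alkyl ether of ring B and both stereocentres are inert.

Step 8
Reactants: 12 (2S)-2-[(2S)-1-hydroxypropan-2-yl]-2,3-dihydro-1-benzofuran-5-carbaldehyde; 13 (2E)-3-(4-hydroxyphenyl)prop-2-enoic acid (4-hydroxycinnamic acid)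
Product: 14 (2S)-2-[(2S)-5-formyl-2,3-dihydro-1-benzofuran-2-yl]propyl (2E)-3-(4-hydroxyphenyl)prop-2-enoate
Conditions: PPh3, DIAD, THF, 0 °C → rt
Reagents that add atoms: none
Why: Mitsunobu esterification: the carboxylic acid of 13, far more acidic than its phenol, protonates the betaine and the carboxylate displaces the activated primary oxygen of 12, so the ester should form chemoselectively without phenol protection and without touching a stereocentre.

Step 9
Reactants: 14 (2S)-2-[(2S)-5-formyl-2,3-dihydro-1-benzofuran-2-yl]propyl (2E)-3-(4-hydroxyphenyl)prop-2-enoate; 15 malonic acid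
Product: 17 (2E)-3-[(2S)-2-{(2S)-1-[(2E)-3-(4-hydroxyphenyl)prop-2-enoyl]oxypropan-2-yl}-2,3-dihydro-1-benzofuran-5-yl]prop-2-enoic acid, via arylidenemalonic acid 16 (not isolated)
Conditions: pyridine, piperidine (cat.), 85 °C
Reagents that add atoms: none
Why: Knoevenagel–Doebner condensation: amine-catalysed condensation gives the arylidenemalonic acid 16, which decarboxylates in hot pyridine to the thermodynamically favoured (E)-propenoic acid, the ester and the phenol being left untouched.

**Compound list**

1 | (4R)-4-benzyl-3-propanoyl-1,3-oxazolidin-2-one | CCC(=O)N1[C@H](Cc2ccccc2)COC1=O | starting material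
2 | chloroacetaldehyde | ClCC=O | starting material
3 | (4R)-4-benzyl-3-[(1Z)-1-(dibutylboranyloxy)prop-1-en-1-yl]-1,3-oxazolidin-2-one | C/C=C(\OB(CCCC)CCCC)N1[C@H](Cc2ccccc2)COC1=O | intermediate
4 | (4R)-4-benzyl-3-[(2R,3R)-4-chloro-3-(dibutylboranyloxy)-2-methylbutanoyl]-1,3-oxazolidin-2-one | C[C@@H](C(=O)N1[C@H](Cc2ccccc2)COC1=O)[C@@H](OB(CCCC)CCCC)CCl | intermediate
5 | (4R)-4-benzyl-3-[(2R,3R)-4-chloro-3-hydroxy-2-methylbutanoyl]-1,3-oxazolidin-2-one | C[C@@H](C(=O)N1[C@H](Cc2ccccc2)COC1=O)[C@@H](O)CCl | intermediate
6 | (2S,3R)-4-chloro-2-methylbutane-1,3-diol | C[C@@H](CO)[C@@H](O)CCl | intermediate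
7 | (2R,3S)-4-{[tert-butyl(dimethyl)silyl]oxy}-1-chloro-3-methylbutan-2-ol | C[C@@H](CO[Si](C)(C)C(C)(C)C)[C@@H](O)CCl | intermediate
8 | tert-butyl(dimethyl){(2S)-2-[(2R)-oxiran-2-yl]propoxy}silane | C[C@@H](CO[Si](C)(C)C(C)(C)C)[C@@H]1CO1 | intermediate
9 | 4-iodobenzaldehyde | O=Cc1ccc(I)cc1 | starting material
10 | 2-(4-iodophenyl)-1,3-dioxolane | Ic1ccc(cc1)C1OCCO1 | intermediate
11 | tert-butyl{(2S)-2-[(2S)-5-(1,3-dioxolan-2-yl)-2,3-dihydro-1-benzofuran-2-yl]propoxy}dimethylsilane | C[C@@H](CO[Si](C)(C)C(C)(C)C)[C@@H]1Cc2cc(ccc2O1)C1OCCO1 | intermediate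
12 | (2S)-2-[(2S)-1-hydroxypropan-2-yl]-2,3-dihydro-1-benzofuran-5-carbaldehyde | C[C@@H](CO)[C@@H]1Cc2cc(C=O)ccc2O1 | intermediate
13 | (2E)-3-(4-hydroxyphenyl)prop-2-enoic acid | OC(=O)/C=C/c1ccc(O)cc1 | starting material
14 | (2S)-2-[(2S)-5-formyl-2,3-dihydro-1-benzofuran-2-yl]propyl (2E)-3-(4-hydroxyphenyl)prop-2-enoate | C[C@@H](COC(=O)/C=C/c1ccc(O)cc1)[C@@H]1Cc2cc(C=O)ccc2O1 | intermediate
15 | malonic acid | OC(=O)CC(=O)O | starting material
16 | 2-{[(2S)-2-{(2S)-1-[(2E)-3-(4-hydroxyphenyl)prop-2-enoyl]oxypropan-2-yl}-2,3-dihydro-1-benzofuran-5-yl]methylidene}propanedioic acid | C[C@@H](COC(=O)/C=C/c1ccc(O)cc1)[C@@H]1Cc2cc(C=C(C(=O)O)C(=O)O)ccc2O1 | intermediate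
17 | (2E)-3-[(2S)-2-{(2S)-1-[(2E)-3-(4-hydroxyphenyl)prop-2-enoyl]oxypropan-2-yl}-2,3-dihydro-1-benzofuran-5-yl]prop-2-enoic acid | C[C@@H](COC(=O)/C=C/c1ccc(O)cc1)[C@@H]1Cc2cc(/C=C/C(=O)O)ccc2O1 | target

**Step count and risks**

Total step count: 9. Longest linear sequence: 8 steps (steps 1, 2, 3, 4, 6, 7, 8, 9, from 1 to 17).

Steps most likely to fail:

Step 6 (Proposed new method). The palladacycle may undergo a second ortho C–H palladation and alkylation before the norbornene is expelled. The palladium alkoxide may also undergo β-hydride elimination instead of C–O bond formation, or the epoxide may be consumed by halide opening and isomerisation. The fallback forms the two bonds one after the other by known chemistry; it sets out from 8 and comes back to the route at 11. Commercial 3-bromo-4-chlorobenzaldehyde is acetalised as in step 5 to 2-(3-bromo-4-chlorophenyl)-1,3-dioxolane F1. Bromine–magnesium exchange (iPrMgCl·LiCl, THF, −15 °C) gives [2-chloro-5-(1,3-dioxolan-2-yl)phenyl]magnesium chloride F2, which should open 8 at the terminal carbon under CuI catalysis (−30 → 0 °C) to (2S,3S)-4-{[tert-butyl(dimethyl)silyl]oxy}-1-[2-chloro-5-(1,3-dioxolan-2-yl)phenyl]-3-methylbutan-2-ol F3. Intramolecular palladium-catalysed C–O coupling (Buchwald–Hartwig etherification: Pd(OAc)2, a bulky di-tert-butylbiarylphosphine, Cs2CO3, toluene, 80 °C) then closes ring B and gives 11.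

Step 8. The activated alcohol may alkylate the phenol oxygen of 13 or of the product, and activation of the β-branched alcohol may be slow, so that oligomeric ethers form. The fallback replaces the redox condensation by acylation with a phenol-protected acid; it sets out from 12 and comes back at 14. Carbodiimide (Steglich) esterification of 12 with commercial (2E)-3-(4-acetoxyphenyl)prop-2-enoic acid (EDC·HCl, DMAP, CH2Cl2, 0 °C → rt) should give (2S)-2-[(2S)-5-formyl-2,3-dihydro-1-benzofuran-2-yl]propyl (2E)-3-(4-acetoxyphenyl)prop-2-enoate F4. Brief methanolysis of the aryl acetate (K2CO3 cat., MeOH, 0 °C), which is far faster than that of the alkyl cinnamate, returns 14.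

Step 9. Prolonged heating with amines may cause conjugate addition or acyl transfer at the phenolic cinnamate ester, and decarboxylation of 16 may stall. The fallback builds the propenoic acid by olefination and acidolysis; it sets out from 14 and comes back at 17. Wittig olefination of 14 with tert-butyl (triphenylphosphoranylidene)acetate (toluene, 60 °C) should give, with E selectivity, tert-butyl (2E)-3-[(2S)-2-{(2S)-1-[(2E)-3-(4-hydroxyphenyl)prop-2-enoyl]oxypropan-2-yl}-2,3-dihydro-1-benzofuran-5-yl]prop-2-enoate F5. Cleavage of the tert-butyl ester (TFA, CH2Cl2, anisole as cation scavenger, 0 °C → rt) gives 17.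

**Further compounds**

F1 | step 6 | 2-(3-bromo-4-chlorophenyl)-1,3-dioxolane | Clc1ccc(cc1Br)C1OCCO1
F2 | step 6 | [2-chloro-5-(1,3-dioxolan-2-yl)phenyl]magnesium chloride | Cl[Mg]c1cc(ccc1Cl)C1OCCO1
F3 | step 6 | (2S,3S)-4-{[tert-butyl(dimethyl)silyl]oxy}-1-[2-chloro-5-(1,3-dioxolan-2-yl)phenyl]-3-methylbutan-2-ol | C[C@@H](CO[Si](C)(C)C(C)(C)C)[C@@H](O)Cc1cc(ccc1Cl)C1OCCO1
F4 | step 8 | (2S)-2-[(2S)-5-formyl-2,3-dihydro-1-benzofuran-2-yl]propyl (2E)-3-(4-acetoxyphenyl)prop-2-enoate | C[C@@H](COC(=O)/C=C/c1ccc(OC(C)=O)cc1)[C@@H]1Cc2cc(C=O)ccc2O1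
F5 | step 9 | tert-butyl (2E)-3-[(2S)-2-{(2S)-1-[(2E)-3-(4-hydroxyphenyl)prop-2-enoyl]oxypropan-2-yl}-2,3-dihydro-1-benzofuran-5-yl]prop-2-enoate | C[C@@H](COC(=O)/C=C/c1ccc(O)cc1)[C@@H]1Cc2cc(/C=C/C(=O)OC(C)(C)C)ccc2O1
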